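Late in the dusk, dawn and summer runs X is still sinking slowly: in the dusk run it goes from 42.2% at 8.00 min to 23.9% at 80.0 min. The question is what this same charge gives in other vessels.

| setting | dusk | dawn | summer | Sunday's | Tuesday's | Wednesday's |
|---|---|---|---|---|---|---|
| Q | 37 mM | 52 mM | 81 mM | 37 mM | 37 mM | 37 mM |
| remark | run made earlier | run made earlier | run made earlier | everything together in a closed stirred flask, run for 80 min | a single well-mixed tank run continuously and read at steady state, 80 min in it on average | a single well-mixed tank run continuously and read at steady state, 400 min in it on average |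
| time |  |  |  | 80 min |  |  |

| run | time / min | X / % | D / % |
|---|---|---|---|
| dusk | 8.00 | 42.2 | 3.1 |
| dusk | 20.0 | 38.3 | 10.2 |
| dusk | 40.0 | 31.5 | 18.6 |
| dusk | 60.0 | 29.3 | 25.6 |
| dusk | 80.0 | 23.9 | 31.8 |
| dawn | 8.00 | 42.5 | 6.0 |
| dawn | 20.0 | 38.5 | 10.3 |
| dawn | 40.0 | 33.0 | 20.4 |
| dawn | 60.0 | 28.7 | 24.9 |
| dawn | 80.0 | 26.2 | 30.7 |
| summer | 6.00 | 44.4 | 1.8 |
| summer | 12.0 | 41.6 | 5.9 |
| summer | 25.0 | 39.0 | 11.8 |
| summer | 40.0 | 35.1 | 16.3 |
| summer | 80.0 | 26.2 | 27.5 |

(standard deviation of a reading: 1 percentage point)

- percentages count the Q that a species holds: one E counts as two
- X is meant together with its E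
- the stated concentrations are those of everything mixed, before any reaction; amounts are the same in each set-up
- the earlier runs were read with a standard deviation of 1 percentage point
- what may be going on: Q <-> D; Q + X <-> E; Q <-> X; X <-> D; X -> J
- the earlier runs were made in a closed, stirred flask
- in an amount of X, one E counts as one X

* the set-up with the highest share of X in all that became X or D or J, at the outlet or at the end ("none" if the first two lie within 2 percentage points) (Sunday's / Tuesday's / Wednesday's / none)
* share of X in all that became X or D or J, at the outlet or at the end, Sunday's
* share of X in all that became X or D or J, at the outlet or at the end, Tuesday's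
* share of X in all that became X or D or J, at the outlet or at the end, Wednesday's

I build the flask up one process at a time. First comes the main step, Q ⇌ X. In the dusk run X already stands at 42.2% at 8.00 min, more than D at 3.1%, so I treat Q and X as one pool in which X keeps a fixed part, and [Q] + [X] is the concentration that sets the rate. With this step by itself, X is the whole of what became product, a share of 100 percent.

Next comes the drain out of the pool, which I take as pseudo-first-order in [Q] + [X], since X at 80.0 min reads 23.9% in the dusk run and 26.2% in the summer run, on a charge twice as large. The drain constant, the fraction of the pool lost per minute as read from the fall of X in these runs, is 0.00725 min⁻¹. Running the dusk reading back to the start puts X at 44.7% of the pool.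

Sunday's closed flask keeps 56.0% of the pool. In a tank the pool left is the charge divided by one plus the drain constant times the mean stay, so Tuesday's keeps 63.3% and Wednesday's 25.6%. The share is X over X plus what has drained, which brings it down to 36.3%, 43.5% and 13.4%.

D and J sit together in the drained part of my reckoning. X is read together with its E, so the gap of 0.3 percentage points between dusk and dawn at 8.00 min does not tell how much E stands in the flask, and leaving E out as a separate term is an assumption of mine. I commit to Tuesday's, ahead of Sunday's by 7.2 points.

The forecast says: “The pool then drains first-order”. It gives 36% (33% to 39%), 43.5% (40% to 47%) and 13.5% (10% to 19%), and it picks Tuesday's.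

The flask gives 34.5%, 42.2% and 16.1%, with Tuesday's highest, each inside the forecast's range.

    Q ⇌ D (K = 4.10, k = 0.480 h⁻¹)
    Q + X ⇌ E, settled at all times (K = 32.0 M⁻¹)
    Q ⇌ X (K = 0.760, k = 17.0 h⁻¹)
    X ⇌ D (k = 0.520 h⁻¹)
    X → J (k = 0.440 h⁻¹)

Q turns into X with a half-life of 2.4 min, forward step counted, while the drain constant gives the pool a half-life of 95.6 min, shorter by a factor of 39.1. The drain constant times the mean stay is 0.580 in Tuesday's tank and 2.90 in Wednesday's tank, where the share of X stands at 16.1%.

(The runs were generated by integration on assumed constants.)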